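the same everywhere: substrate 10 mM

| flask | partner | remark | time |
|---|---|---|---|
| oak | 5.3 mM | run made earlier |  |
| ash | 23 mM | run made earlier |  |
| summer | 9.00 mM |  | 10 d |
| dawn | 27.0 mM |  | 10 d |

| run | time / d | target / % | side product / % | isomer of the product / % | substrate / % | intermediate / % |
|---|---|---|---|---|---|---|
| oak | 1.25 | 1.7 | 30.1 | 0.2 | 26.7 | 0.4 |
| oak | 2.50 | 1.4 | 36.8 | 0.5 | 14.1 | 0 |
| oak | 4.00 | 1.7 | 41.0 | 0 | 9.5 | 0.6 |
| oak | 5.00 | 1.6 | 42.2 | 0.2 | 7.3 | 0.2 |
| oak | 6.00 | 0.6 | 43.4 | 0.2 | 5.9 | 0.6 |
| oak | 8.00 | 0.7 | 45.2 | 0.6 | 3.8 | 0.4 |
| ash | 1.25 | 4.3 | 76.7 | 0 | 3.2 | 1.1 |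
| ash | 2.50 | 3.6 | 81.6 | 1.1 | 0 | 0 |
| ash | 4.00 | 1.3 | 82.3 | 0.2 | 0.7 | 0 |
| ash | 5.00 | 1.0 | 83.4 | 0.4 | 0 | 0 |
| ash | 6.00 | 0.9 | 83.6 | 0.3 | 0 | 0 |
| ash | 8.00 | 1.0 | 84.3 | 0 | 0.2 | 0 |

(standard deviation of a reading: 0.5 percentage points)
- which of these there is most of at the end, counted by the substrate in it, summer (substrate / intermediate / side product / isomer of the product / target)
- which of these there is most of at the end, counted by the substrate in it, dawn (substrate / intermediate / side product / isomer of the product / target)
- final amount of the leader among these, as a percentage of the substrate charged, in summer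
- final amount of the leader among these, as a percentage of the substrate charged, in dawn
- the earlier runs were read with a standard deviation of 0.5 percentage points
- a reading or a percentage of target counts all its forms, free or not
- a reading of substrate is of its free form alone

- Substrate is conserved, so whatever part of the charge the five read species fail to account for stands in something unread. This unseen share is 49.3% in oak and 14.5% in ash at 8.00 d.
- If that loss goes with c_substrate² and side product with c_substrate·c_partner, their ratio is a constant, the selectivity factor of the pair, times c_substrate/c_partner. The unseen share multiplied by c_partner/c_substrate should then change little: oak gives 0.261 and ash 0.334.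
- Their mean, 0.297, is the loss product.
- For another leader, side product has to end below target or substrate. The highest target reading is 4.3%, in ash, and side product under a target of that size needs an unseen share past about 91.4%, the small species aside. Substrate as leader needs to stand above side product at the end, and the last oak reading has substrate at 3.8% beside side product at 45.2%.
- The reckoning made here puts the unseen share of summer at 33.0%, which is below that mark. Side product in summer then stands near 67.0%, between 62.9% and 71.0% on the two single runs.
- With the ash value, side product in dawn stands near 87.6%.
- The forecast names side product for summer at 63.5% (58% to 69%) and side product for dawn at 86% (83% to 89%), a little below the reckoning here. Its ground: “It is larger at low partner, so it looks like an irreversible loss second order in substrate”.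
- The flasks give side product at 64.9% in summer and side product at 86.6% in dawn.

    intermediate → side product (k = 0.870 h⁻¹)
    intermediate ⇌ isomer of the product (K = 3.10, k = 0.00120 h⁻¹)
    substrate + target ⇌ idle adduct, settled at all times (K = 93.0 M⁻¹)
    2 substrate → homo dimer (k = 2.40 M⁻¹ h⁻¹)
    intermediate ⇌ target (K = 5.00, k = 0.0670 h⁻¹)
    substrate + partner → intermediate + by-product (k = 6.40 M⁻¹ h⁻¹)

- The unseen share is homo dimer, two substrate in each. It holds 34.3% of the charge in summer, which makes a loss product of 0.309 beside the carried 0.297. In dawn it holds 12.9%, and the product is 0.349, a little higher than the 0.334 of ash. The run without this step shows what the loss costs: side product in dawn reaches 99.5% instead of 86.6%, the main reason for its shortfall.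

Readings and results come from a simulation for an exercise, and the scatter is random.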